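**Retrosynthetic overview**
- Ring B is made last: thermolysis of a 4-alkynyl-4-hydroxycyclobutenone opens to an enynylketene, which closes the quinone C–C bond as an aryl/phenoxyl diradical (Moore rearrangement), followed by H-atom transfer.
- The cyclobutenone comes from the lithium acetylide of (S)-3-ethynyl-6,7-dimethoxychroman-8-ol and dimethyl squarate; squaric acid supplies the four oxygenated ring-B carbons.
- C3 is set by iridium-catalysed asymmetric hydrogenation of the 2H-chromene-3-carboxylate; the ester is then homologated to the alkyne in one pot.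
- The pyran ring is closed by DABCO annulation of 2,3-dihydroxy-4,5-dimethoxybenzaldehyde with methyl acrylate.
- Ring A oxygenation is built on catechol (methylation, ortho-lithiation/oxidation, formylation, Dakin, formylation). Ring order: A, then pyran, then B.

Assumption: the SMILES defines C3 of the chroman as S; the carbinol centre of 19 is formed as an epimer mixture and is left undefined because step 11 destroys it.

**Step 1**
Reactants: 1 squaric acid
Product: 2 dimethyl squarate (3,4-dimethoxycyclobut-3-ene-1,2-dione)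
Conditions: HC(OMe)3, MeOH, reflux, 24 h
Reagents that add atoms: trimethyl orthoformate, COC(OC)OC
Why: Orthoester O-alkylation of the vinylogous acid is the standard high-yield preparation of dimethyl squarate.

**Step 2**
Reactants: 3 catechol
Product: 4 1,2-dimethoxybenzene (veratrole)
Conditions: MeI, K2CO3, acetone, reflux
Reagents that add atoms: iodomethane, CI
Why: Williamson O-methylation of both phenols.

**Step 3**
Reactants: 4 1,2-dimethoxybenzene
Product: 7 2,3-dimethoxyphenol, via 2,3-dimethoxyphenyllithium 5 (not isolated), via lithium aryltrimethoxyborate 6 (not isolated)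
Conditions: n-BuLi, TMEDA, THF, 0 °C to rt; B(OMe)3, −78 °C to rt; AcOH, 30% H2O2, 0 °C to rt
Reagents that add atoms: hydrogen peroxide, OO
Why: Directed ortho-metalation next to OMe, borylation and oxidative C–B to C–O migration give the phenol at C3 only.

**Step 4**
Reactants: 7 2,3-dimethoxyphenol
Product: 8 2-hydroxy-3,4-dimethoxybenzaldehyde
Conditions: MgCl2, Et3N, (CH2O)n, MeCN, reflux; then 1 M HCl
Reagents that add atoms: formaldehyde (as paraformaldehyde), C=O
Why: Casnati–Skattebøl magnesium-phenoxide ortho-formylation goes only to the single free ortho position, as in guaiacol to o-vanillin.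

**Step 5**
Reactants: 8 2-hydroxy-3,4-dimethoxybenzaldehyde
Product: 10 3,4-dimethoxybenzene-1,2-diol, via aryl formate 9 (not isolated)
Conditions: 30% H2O2 (1.1 equiv), NaOH (1.05 equiv), H2O/THF, 0 °C to rt, argon; then dilute HCl
Reagents that add atoms: hydrogen peroxide, OO
Why: Dakin oxidation of an ortho-hydroxybenzaldehyde (aryl migration to peroxide oxygen, then formate hydrolysis) replaces CHO by OH.

**Step 6**
Reactants: 10 3,4-dimethoxybenzene-1,2-diol
Product: 11 2,3-dihydroxy-4,5-dimethoxybenzaldehyde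
Conditions: MgCl2, Et3N, (CH2O)n, THF, reflux, argon; then 1 M HCl
Reagents that add atoms: formaldehyde (as paraformaldehyde), C=O
Why: The same magnesium-directed ortho-formylation can only reach the one free position ortho to a phenoxide oxygen, which is also para to a methoxy group.

**Step 7**
Reactants: 11 2,3-dihydroxy-4,5-dimethoxybenzaldehyde; 12 methyl acrylate
Product: 14 methyl 8-hydroxy-6,7-dimethoxy-2H-chromene-3-carboxylate, via 4-hydroxychroman ester 13 (not isolated)
Conditions: methyl acrylate (5 equiv), DABCO (1 equiv), CHCl3/H2O, rt to 45 °C, 3–5 d, argon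
Reagents that add atoms: none
Why: Baylis–Hillman-type annulation of a salicylaldehyde with an acrylate, then dehydration of 13; only the 2-OH can close the six-membered ring, so the 3-OH remains as the future 8-OH.

**Step 8**
Reactants: 14 methyl 8-hydroxy-6,7-dimethoxy-2H-chromene-3-carboxylate
Product: 15 methyl (3R)-8-hydroxy-6,7-dimethoxy-3,4-dihydro-2H-chromene-3-carboxylate
Conditions: H2 (50 bar), [Ir(cod)((S)-tBu-PHOX)][B(3,5-(CF3)2C6H3)4] (2 mol%), CH2Cl2, rt
Reagents that add atoms: none
Why: Iridium–phosphinooxazoline asymmetric hydrogenation of a trisubstituted α-substituted cinnamate-type ester sets C3 by ligand-controlled facial delivery of H2; the sense is checked on the first run and the antipodal ligand is used if the 3S ester forms.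

**Step 9**
Reactants: 15 methyl (3R)-8-hydroxy-6,7-dimethoxy-3,4-dihydro-2H-chromene-3-carboxylate
Product: 17 (3S)-3-ethynyl-6,7-dimethoxy-3,4-dihydro-2H-chromen-8-ol, via chroman-3-carbaldehyde 16 (not isolated)
Conditions: iBu2AlH (2.2 equiv), CH2Cl2, −78 °C; then MeOH, K2CO3, dimethyl (1-diazo-2-oxopropyl)phosphonate, −78 °C to rt
Reagents that add atoms: dimethyl (1-diazo-2-oxopropyl)phosphonate, CC(=O)C(=[N+]=[N-])P(=O)(OC)OC
Why: One-pot partial ester reduction and Ohira–Bestmann (Seyferth–Gilbert) homologation, as used on Roche-type β-alkoxy aldehydes, keeps the aldehyde transient so C3 is not epimerised; the descriptor changes from R to S only through CIP priorities.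

**Step 10**
Reactants: 17 (3S)-3-ethynyl-6,7-dimethoxy-3,4-dihydro-2H-chromen-8-ol; 2 dimethyl squarate
Product: 19 4-hydroxy-4-{[(3S)-8-hydroxy-6,7-dimethoxy-3,4-dihydro-2H-chromen-3-yl]ethynyl}-2,3-dimethoxycyclobut-2-en-1-one (both carbinol epimers), via dilithio acetylide phenoxide 18 (not isolated)
Conditions: n-BuLi (2.05 equiv), THF, −78 °C; then 2 (1.2 equiv), −78 °C, 1 h; sat. NH4Cl
Reagents that add atoms: none
Why: 1,2-Addition of a lithium acetylide to one carbonyl of a squarate ester is fast at −78 °C, where the hindered lithium phenoxide is inert.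

**Step 11**
Reactants: 19 4-hydroxy-4-{[(3S)-8-hydroxy-6,7-dimethoxy-3,4-dihydro-2H-chromen-3-yl]ethynyl}-2,3-dimethoxycyclobut-2-en-1-one
Product: 22 5-[(3S)-8-hydroxy-6,7-dimethoxy-3,4-dihydro-2H-chromen-3-yl]-2,3-dimethoxycyclohexa-2,5-diene-1,4-dione (target), via enynylketene 20 (not isolated), via aryl phenoxyl diradical 21 (not isolated)
Conditions: p-xylene (0.01 M), 138 °C, argon, 1 h
Reagents that add atoms: none
Why: Moore rearrangement: 4π ring opening (OH outward) gives (Z)-enynylketene 20, its ketene carbon bonds to the distal alkyne carbon to give the aryl σ/phenoxyl diradical 21, and H-atom transfer from the neighbouring O–H to the carbon radical gives the quinone; alkyl-substituted alkynes favour this six-membered closure and no radical sits on C3, so the stereocentre is untouched.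

**Compound list**
1 | squaric acid (3,4-dihydroxycyclobut-3-ene-1,2-dione) | OC1=C(O)C(=O)C1=O | starting material
2 | dimethyl squarate | COC1=C(OC)C(=O)C1=O | intermediate
3 | catechol | Oc1ccccc1O | starting material
4 | 1,2-dimethoxybenzene | COc1ccccc1OC | intermediate
5 | 2,3-dimethoxyphenyllithium | [Li]c1cccc(OC)c1OC | intermediate (not isolated)
6 | lithium trimethoxy(2,3-dimethoxyphenyl)borate | [Li+].CO[B-](OC)(OC)c1cccc(OC)c1OC | intermediate (not isolated)
7 | 2,3-dimethoxyphenol | COc1cccc(O)c1OC | intermediate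
8 | 2-hydroxy-3,4-dimethoxybenzaldehyde | O=Cc1ccc(OC)c(OC)c1O | intermediate
9 | 2-hydroxy-3,4-dimethoxyphenyl formate | O=COc1ccc(OC)c(OC)c1O | intermediate (not isolated)
10 | 3,4-dimethoxybenzene-1,2-diol | Oc1ccc(OC)c(OC)c1O | intermediate
11 | 2,3-dihydroxy-4,5-dimethoxybenzaldehyde | O=Cc1cc(OC)c(OC)c(O)c1O | intermediate
12 | methyl acrylate | C=CC(=O)OC | starting material
13 | methyl 4,8-dihydroxy-6,7-dimethoxy-3,4-dihydro-2H-chromene-3-carboxylate (diastereomer mixture) | COC(=O)C1COc2c(O)c(OC)c(OC)cc2C1O | intermediate (not isolated)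
14 | methyl 8-hydroxy-6,7-dimethoxy-2H-chromene-3-carboxylate | COC(=O)C1=Cc2cc(OC)c(OC)c(O)c2OC1 | intermediate
15 | methyl (3R)-8-hydroxy-6,7-dimethoxy-3,4-dihydro-2H-chromene-3-carboxylate | COC(=O)[C@H]1COc2c(O)c(OC)c(OC)cc2C1 | intermediate
16 | (3R)-8-hydroxy-6,7-dimethoxy-3,4-dihydro-2H-chromene-3-carbaldehyde | O=C[C@H]1COc2c(O)c(OC)c(OC)cc2C1 | intermediate (not isolated)
17 | (3S)-3-ethynyl-6,7-dimethoxy-3,4-dihydro-2H-chromen-8-ol | C#C[C@H]1COc2c(O)c(OC)c(OC)cc2C1 | intermediate
18 | dilithium salt of 17 (lithium acetylide, lithium phenoxide) | [Li]C#C[C@H]1COc2c(O[Li])c(OC)c(OC)cc2C1 | intermediate (not isolated)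
19 | 4-hydroxy-4-{[(3S)-8-hydroxy-6,7-dimethoxy-3,4-dihydro-2H-chromen-3-yl]ethynyl}-2,3-dimethoxycyclobut-2-en-1-one (both carbinol epimers) | COC1=C(OC)C(O)(C#C[C@H]2COc3c(O)c(OC)c(OC)cc3C2)C1=O | intermediate
20 | (3Z)-4-hydroxy-6-[(3S)-8-hydroxy-6,7-dimethoxy-3,4-dihydro-2H-chromen-3-yl]-2,3-dimethoxyhexa-1,3-dien-5-yn-1-one | O=C=C(OC)/C(OC)=C(O)\C#C[C@H]1COc2c(O)c(OC)c(OC)cc2C1 | intermediate (not isolated)
21 | aryl σ/phenoxyl diradical (4-hydroxy-2,3-dimethoxy-6-[(3S)-chroman-3-yl]phenoxyl with the radical carbon at C5) | [O]c1c(OC)c(OC)c(O)[c]c1[C@H]2COc3c(O)c(OC)c(OC)cc3C2 | intermediate (not isolated)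
22 | 5-[(3S)-8-hydroxy-6,7-dimethoxy-3,4-dihydro-2H-chromen-3-yl]-2,3-dimethoxycyclohexa-2,5-diene-1,4-dione | COC1=C(OC)C(=O)C([C@H]2COc3c(cc(OC)c(OC)c3O)C2)=CC1=O | target

**Step count**
Total: 11 steps. Longest linear sequence: 10 steps (catechol 3 to 22, steps 2–11); step 1 is a one-step side branch.

**Steps most likely to fail, with fallbacks**

Step 11 (Moore rearrangement). The risks are competing five-membered closure to a 2-alkylidene-cyclopentene-1,3-dione, 1,5-H abstraction from C2–H or C4–H by the aryl radical, and trapping of the ketene by the free phenol. The fallback sets out from 19 and returns at 22. The alkyne of 19 is semi-hydrogenated (H2 1 bar, Pd/CaCO3 poisoned with Pb(OAc)2, quinoline, EtOAc) to 4-hydroxy-4-{(Z)-2-[(3S)-8-hydroxy-6,7-dimethoxy-3,4-dihydro-2H-chromen-3-yl]ethenyl}-2,3-dimethoxycyclobut-2-en-1-one F4. Heating in toluene at 110 °C then gives ring opening to a dienylketene, 6π-electrocyclisation and tautomerisation to 5-[(3S)-8-hydroxy-6,7-dimethoxy-3,4-dihydro-2H-chromen-3-yl]-2,3-dimethoxybenzene-1,4-diol F5. Oxidation with Ag2O in Et2O gives 22.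

Step 9 (one-pot reduction/homologation). The risks are over-reduction to the alcohol and base-mediated epimerisation of the β-aryloxy aldehyde, including retro-oxa-Michael ring opening. The fallback sets out from 15 and returns at 17. Full reduction with LiAlH4 in THF at 0 °C gives [(3S)-8-hydroxy-6,7-dimethoxy-3,4-dihydro-2H-chromen-3-yl]methanol F3. Parikh–Doering oxidation (SO3·pyridine, DMSO, iPr2NEt, 0 °C) gives aldehyde 16, isolated crude here. Colvin rearrangement with LiC(N2)SiMe3 (from Me3SiCHN2 and n-BuLi, 2.1 equiv, THF, −78 to 0 °C) then gives 17 without a protic base.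

Step 8 (asymmetric hydrogenation of the ester). The risk is modest enantioselectivity on a substrate with no coordinating group and a free phenol. The fallback sets out from 14 and returns at 15. Saponification (LiOH, THF/H2O) gives 8-hydroxy-6,7-dimethoxy-2H-chromene-3-carboxylic acid F1. Carboxylate-directed hydrogenation (H2 6 bar, [Ir(cod)((Sa,S)-SIPHOX)][B(3,5-(CF3)2C6H3)4], Et3N 0.5 equiv, MeOH) gives (3R)-8-hydroxy-6,7-dimethoxy-3,4-dihydro-2H-chromene-3-carboxylic acid F2, which can be enriched by recrystallisation. Fischer esterification (MeOH, cat. H2SO4, reflux) gives 15.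

**Further compounds**
F1 | step 8 | 8-hydroxy-6,7-dimethoxy-2H-chromene-3-carboxylic acid | OC(=O)C1=Cc2cc(OC)c(OC)c(O)c2OC1
F2 | step 8 | (3R)-8-hydroxy-6,7-dimethoxy-3,4-dihydro-2H-chromene-3-carboxylic acid | OC(=O)[C@H]1COc2c(O)c(OC)c(OC)cc2C1
F3 | step 9 | [(3S)-8-hydroxy-6,7-dimethoxy-3,4-dihydro-2H-chromen-3-yl]methanol | OC[C@H]1COc2c(O)c(OC)c(OC)cc2C1
F4 | step 11 | 4-hydroxy-4-{(Z)-2-[(3S)-8-hydroxy-6,7-dimethoxy-3,4-dihydro-2H-chromen-3-yl]ethenyl}-2,3-dimethoxycyclobut-2-en-1-one (both carbinol epimers) | COC1=C(OC)C(O)(/C=C\[C@H]2COc3c(O)c(OC)c(OC)cc3C2)C1=O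
F5 | step 11 | 5-[(3S)-8-hydroxy-6,7-dimethoxy-3,4-dihydro-2H-chromen-3-yl]-2,3-dimethoxybenzene-1,4-diol | COc1c(OC)c(O)c([C@H]2COc3c(O)c(OC)c(OC)cc3C2)cc1O
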